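A direct plan would buy both benzene rings and join them by an Ullmann etherification: methyl 3-(benzyloxy)-2-bromo-5-methoxybenzoate A1 and 3-(benzyloxy)-5-methylphenol A2 would give the diaryl ether ester A3. Ester reduction, palmitoylation to the dibenzyl ether A4 and debenzylation would follow. Its weakest steps would be:
- the copper-mediated C–O coupling, because the C–Br carbon of A1 lies between an ester and a benzyloxy group on an electron-rich ring, so the coupling would be slow and hydrodebromination would compete;
- the run-up to A1 and A2, because bromination of a 3,5-dioxygenated benzoate would have to choose C2 over C6 and C4, and the symmetric diol would have to be monobenzylated statistically; these steps build nothing;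
- the final hydrogenolysis of A4, because the benzylic C–O bond of the palmitate would be cleaved together with the benzyl ethers, which would force a late chemoselective acylation of a free triol instead.

**Retrosynthetic overview of the new route**
- Ring B is commercial orcinol; ring A (C1 bearing the CH2O group C7, C2–OAr, C3–OH, C5–OMe) is not bought but built last, around the ether oxygen.
- The O–C2 bond is made while C2 is still sp3, as a Williamson ether (orcinol + methyl bromoacetate gives 3), so the hindered aryl–O coupling never arises.
- Key disconnection: ring A is closed from two acyclic esters through the C3–C4 bond (Claisen) and the C1–C2 bond (aldol), then aromatised. Ester 3 gives C2 (with OAr) and C3 (ester C=O, later OH); enol ether 6 gives C4, C5 (OMe in place), C6, C1 and C7 (as CO2Me).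
- The contiguous C1(C7)–C2(OAr)–C3(OH) array and the C5–OMe thus appear differentiated in one step, with no halogenation, no selective O-alkylation and no protecting group before ring closure.
- The end game silylates the two phenols, turns C7 into the palmitate and desilylates with fluoride, so no hydrogenolysis ever meets the benzylic ester.

Key step: step 3

Remark on the chemistry: the target is achiral. The only stereo-element on the route, the (E)-enol ether of 6 and 7, equilibrates under the basic conditions of step 3.

Step 1
Reactants: 1 orcinol (5-methylbenzene-1,3-diol); 2 methyl bromoacetate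
Product: 3 methyl 2-(3-hydroxy-5-methylphenoxy)acetate
Conditions: 1 (3 equiv), K2CO3 (1.2 equiv), acetone, reflux; excess 1 recovered
Reagents that add atoms: none
Why: Williamson O-alkylation of one phenoxide of the symmetric diol by an unhindered α-bromo ester (SN2), with excess orcinol to hold the product at the mono-ether; this sp3 C–O bond is the future C2–O bond of the diaryl ether.

Step 2
Reactants: 4 2-methoxypropene; 5 methyl chlorooxoacetate (methyl oxalyl chloride)
Product: 6 methyl (3E)-4-methoxy-2-oxopent-3-enoate
Conditions: 4 (1.5 equiv), pyridine (1.1 equiv), CH2Cl2, −10 °C to rt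
Reagents that add atoms: none
Why: C-acylation of an enol ether by an oxalyl monoester chloride, the standard entry to 4-alkoxy-2-oxoalk-3-enoates, with pyridine removing HCl from the oxocarbenium intermediate to give the conjugated (E)-β-methoxy enone.

Step 3
Reactants: 3 methyl 2-(3-hydroxy-5-methylphenoxy)acetate; 6 methyl (3E)-4-methoxy-2-oxopent-3-enoate
Product: 9 methyl 3-hydroxy-2-(3-hydroxy-5-methylphenoxy)-5-methoxybenzoate, via triketo ester enol ether 7 (not isolated), via cyclic aldol 8 (not isolated)
Conditions: NaOMe (3.3 equiv), THF with 10 vol% MeOH, 0 °C; 6 (1.4 equiv) added slowly; then 60 °C; 1 M HCl work-up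
Reagents that add atoms: none
Why: Proposed new method: methoxide should deprotonate the γ-methyl of 6, the dienolate should be acylated at its γ-carbon by the activated ester of 3 (Claisen condensation, ring A bond C3–C4) to give 7, the OAr-bearing methylene of 7 should then add to the α-keto ester carbonyl (intramolecular aldol, bond C1–C2) to give 8, and loss of water with enolisation should give the aromatic phenoxide irreversibly. The closest known reaction types are the classical base-mediated cyclocondensation of acetopyruvate esters with acetone to 3-hydroxy-5-methylbenzoates, the γ-acylation of β-alkoxycrotonate dienolates by esters, and the biomimetic aldol aromatisation of 3,5,7-triketo esters; new is the pairing of a 4-alkoxy-2-oxoalk-3-enoate with an α-aryloxy ester. Ring A, the only ring formed, closes by a six-membered intramolecular aldol condensation, and no stereocentre remains because 8 is transient. The step needs only one regiochemical outcome, and the substrates secure it: each partner has a single nucleophilic carbon and a single electrophilic carbon that can reach a six-membered ring, so either order of the two C–C bond formations (Claisen then aldol, or aldol then Dieckmann closure) gives the same 2-aryloxy-3-hydroxy-5-methoxy pattern. The methyl enol ether fixes OMe at C5, holds C2 and C5 of 6 cis, and cannot be expelled by O-cyclisation (that would need a four-membered ring), so no γ-pyrone can form, while retro-Claisen, retro-aldol and five-ring Dieckmann side equilibria are reversible in NaOMe/MeOH and should drain into the arene. Slow addition of 6 to excess base keeps it as the dienolate and limits its self-condensation, and the ring B phenoxide is a spectator whose O-acylation or O-vinylation would be reversed by methoxide.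

Step 4
Reactants: 9 methyl 3-hydroxy-2-(3-hydroxy-5-methylphenoxy)-5-methoxybenzoate
Product: 10 methyl 3-[(tert-butyldimethylsilyl)oxy]-2-{3-[(tert-butyldimethylsilyl)oxy]-5-methylphenoxy}-5-methoxybenzoate
Conditions: TBSCl (2.5 equiv), imidazole (5 equiv), DMF, rt
Reagents that add atoms: tert-butyldimethylsilyl chloride, CC(C)(C)[Si](C)(C)Cl
Why: imidazole-promoted silylation of both phenols, so that the hydride and the acid chloride of the next steps meet no acidic OH; aryl silyl ethers can later be cleaved without touching an alkyl ester.

Step 5
Reactants: 10 methyl 3-[(tert-butyldimethylsilyl)oxy]-2-{3-[(tert-butyldimethylsilyl)oxy]-5-methylphenoxy}-5-methoxybenzoate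
Product: 11 {3-[(tert-butyldimethylsilyl)oxy]-2-{3-[(tert-butyldimethylsilyl)oxy]-5-methylphenoxy}-5-methoxyphenyl}methanol
Conditions: i-Bu2AlH (2.5 equiv), CH2Cl2, −78 to 0 °C; aq. potassium sodium tartrate
Reagents that add atoms: none
Why: hydride reduction of the aryl ester to the benzylic alcohol with i-Bu2AlH, to which aryl silyl ethers, the methyl ether and the diaryl ether are inert at low temperature.

Step 6
Reactants: 11 {3-[(tert-butyldimethylsilyl)oxy]-2-{3-[(tert-butyldimethylsilyl)oxy]-5-methylphenoxy}-5-methoxyphenyl}methanol; 12 palmitoyl chloride (hexadecanoyl chloride)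
Product: 13 {3-[(tert-butyldimethylsilyl)oxy]-2-{3-[(tert-butyldimethylsilyl)oxy]-5-methylphenoxy}-5-methoxyphenyl}methyl hexadecanoate
Conditions: 12 (1.2 equiv), pyridine (2 equiv), DMAP (cat.), CH2Cl2, 0 °C to rt
Reagents that add atoms: none
Why: acylation of the only free hydroxyl, a primary benzylic alcohol, by the acid chloride under nucleophilic catalysis.

Step 7
Reactants: 13 {3-[(tert-butyldimethylsilyl)oxy]-2-{3-[(tert-butyldimethylsilyl)oxy]-5-methylphenoxy}-5-methoxyphenyl}methyl hexadecanoate
Product: 14 betaethrin H
Conditions: n-Bu4NF (2.4 equiv), AcOH (2.6 equiv), THF, 0 °C to rt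
Reagents that add atoms: none
Why: fluoride cleavage of the two aryl silyl ethers, buffered with acetic acid so that the phenoxides are protonated at once and cannot attack the palmitate; the benzylic ester has no ortho or para OH, so no quinone methide path is open.

**Compound list**
1 | orcinol (5-methylbenzene-1,3-diol) | Cc1cc(O)cc(O)c1 | starting material
2 | methyl bromoacetate | COC(=O)CBr | starting material
3 | methyl 2-(3-hydroxy-5-methylphenoxy)acetate | COC(=O)COc1cc(C)cc(O)c1 | intermediate
4 | 2-methoxypropene | COC(C)=C | starting material
5 | methyl chlorooxoacetate (methyl oxalyl chloride) | COC(=O)C(=O)Cl | starting material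
6 | methyl (3E)-4-methoxy-2-oxopent-3-enoate | COC(=O)C(=O)/C=C(/OC)C | intermediate
7 | methyl (3E)-7-(3-hydroxy-5-methylphenoxy)-4-methoxy-2,6-dioxohept-3-enoate | COC(=O)C(=O)/C=C(/OC)CC(=O)COc1cc(C)cc(O)c1 | intermediate
8 | methyl 1-hydroxy-6-(3-hydroxy-5-methylphenoxy)-3-methoxy-5-oxocyclohex-2-ene-1-carboxylate (racemic, mixture of diastereomers) | COC(=O)C1(O)C=C(OC)CC(=O)C1Oc1cc(C)cc(O)c1 | intermediate
9 | methyl 3-hydroxy-2-(3-hydroxy-5-methylphenoxy)-5-methoxybenzoate | COC(=O)c1cc(OC)cc(O)c1Oc1cc(C)cc(O)c1 | intermediate
10 | methyl 3-[(tert-butyldimethylsilyl)oxy]-2-{3-[(tert-butyldimethylsilyl)oxy]-5-methylphenoxy}-5-methoxybenzoate | COC(=O)c1cc(OC)cc(O[Si](C)(C)C(C)(C)C)c1Oc1cc(C)cc(O[Si](C)(C)C(C)(C)C)c1 | intermediate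
11 | {3-[(tert-butyldimethylsilyl)oxy]-2-{3-[(tert-butyldimethylsilyl)oxy]-5-methylphenoxy}-5-methoxyphenyl}methanol | OCc1cc(OC)cc(O[Si](C)(C)C(C)(C)C)c1Oc1cc(C)cc(O[Si](C)(C)C(C)(C)C)c1 | intermediate
12 | palmitoyl chloride (hexadecanoyl chloride) | CCCCCCCCCCCCCCCC(=O)Cl | starting material
13 | {3-[(tert-butyldimethylsilyl)oxy]-2-{3-[(tert-butyldimethylsilyl)oxy]-5-methylphenoxy}-5-methoxyphenyl}methyl hexadecanoate | CCCCCCCCCCCCCCCC(=O)OCc1cc(OC)cc(O[Si](C)(C)C(C)(C)C)c1Oc1cc(C)cc(O[Si](C)(C)C(C)(C)C)c1 | intermediate
14 | betaethrin H, [3-hydroxy-2-(3-hydroxy-5-methylphenoxy)-5-methoxyphenyl]methyl hexadecanoate | CCCCCCCCCCCCCCCC(=O)OCc1cc(OC)cc(O)c1Oc1cc(C)cc(O)c1 | target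

**Step count:** 7 steps in total. The longest linear sequence is 6 steps (1 → 3 → 9 → 10 → 11 → 13 → 14); step 2 runs in parallel.

**Steps most likely to fail**

Step 3 (proposed new method). The dienolate of 6 may condense with itself, the stabilised dienolate may be too weak a nucleophile for the methyl ester of 3, or the Claisen and aldol equilibria may not drain to the arene. The fallback sets out from orcinol 1 and comes back at 9. It takes ring A from a preformed benzene and brings ring B in as a masked, non-aromatic ring, using known reactions only. Orcinol 1 would be hydrogenated (H2, Rh/Al2O3, aq. NaOH) to 5-methylcyclohexane-1,3-dione F1 (also commercial), and (COCl)2 with catalytic DMF would convert this into 3-chloro-5-methylcyclohex-2-en-1-one F2. Commercial methyl 2-hydroxy-5-methoxybenzoate would be formylated ortho to the hydroxyl by a Duff reaction (hexamethylenetetramine, CF3CO2H) to methyl 3-formyl-2-hydroxy-5-methoxybenzoate F3. Its phenoxide (Cs2CO3, DMF, 80 °C) would displace chloride from F2 by addition–elimination to give methyl 3-formyl-5-methoxy-2-[(5-methyl-3-oxocyclohex-1-en-1-yl)oxy]benzoate F4. Dehydrogenation (catalytic I2 in DMSO, or Pd(OCOCF3)2 under O2) would aromatise the enone ring to methyl 3-formyl-2-(3-hydroxy-5-methylphenoxy)-5-methoxybenzoate F5. Dakin-type Baeyer–Villiger oxidation of the aldehyde (mCPBA, CH2Cl2) would give methyl 3-(formyloxy)-2-(3-hydroxy-5-methylphenoxy)-5-methoxybenzoate F6, and methanolysis (K2CO3, MeOH) would give 9.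

Step 2. Acid-induced oligomerisation of the enol ether, addition of HCl, or double acylation may take the place of clean C-acylation. The fallback sets out from 5 and comes back at 6. CuI-catalysed coupling of 5 with propyne (Et3N, THF) would give methyl 2-oxopent-3-ynoate F7. Base-catalysed conjugate addition of methanol (MeOH, catalytic DABCO) to this ynone would give the (E)-β-methoxy enone 6.

Step 7. Fluoride or a liberated phenoxide may cleave or transfer the palmitoyl group, or the silyl ether at C3, which is flanked by the aryloxy group, may be lost incompletely. The fallback sets out from 11 and comes back at 14. It reverses the order: the silyl groups would be removed before the ester exists, and the ester would then be formed chemoselectively. n-Bu4NF in THF would convert 11 into 3-(hydroxymethyl)-2-(3-hydroxy-5-methylphenoxy)-5-methoxyphenol F8. A Mitsunobu esterification with palmitic acid (PPh3, DIAD, THF, 0 °C) should then acylate only the primary benzylic alcohol, because the carboxylic acid is far more acidic than the two phenols and is the pronucleophile that is activated; this would give 14.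

**Further compounds**
F1 | step 3 | 5-methylcyclohexane-1,3-dione | CC1CC(=O)CC(=O)C1
F2 | step 3 | 3-chloro-5-methylcyclohex-2-en-1-one (racemic) | CC1CC(=O)C=C(Cl)C1
F3 | step 3 | methyl 3-formyl-2-hydroxy-5-methoxybenzoate | COC(=O)c1cc(OC)cc(C=O)c1O
F4 | step 3 | methyl 3-formyl-5-methoxy-2-[(5-methyl-3-oxocyclohex-1-en-1-yl)oxy]benzoate (racemic) | COC(=O)c1cc(OC)cc(C=O)c1OC1=CC(=O)CC(C)C1
F5 | step 3 | methyl 3-formyl-2-(3-hydroxy-5-methylphenoxy)-5-methoxybenzoate | COC(=O)c1cc(OC)cc(C=O)c1Oc1cc(C)cc(O)c1
F6 | step 3 | methyl 3-(formyloxy)-2-(3-hydroxy-5-methylphenoxy)-5-methoxybenzoate | COC(=O)c1cc(OC)cc(OC=O)c1Oc1cc(C)cc(O)c1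
F7 | step 2 | methyl 2-oxopent-3-ynoate | COC(=O)C(=O)C#CC
F8 | step 7 | 3-(hydroxymethyl)-2-(3-hydroxy-5-methylphenoxy)-5-methoxyphenol | OCc1cc(OC)cc(O)c1Oc1cc(C)cc(O)c1
A1 | direct plan | methyl 3-(benzyloxy)-2-bromo-5-methoxybenzoate | COC(=O)c1cc(OC)cc(OCc2ccccc2)c1Br
A2 | direct plan | 3-(benzyloxy)-5-methylphenol | Cc1cc(O)cc(OCc2ccccc2)c1
A3 | direct plan | methyl 3-(benzyloxy)-2-[3-(benzyloxy)-5-methylphenoxy]-5-methoxybenzoate | COC(=O)c1cc(OC)cc(OCc2ccccc2)c1Oc1cc(C)cc(OCc2ccccc2)c1
A4 | direct plan | {3-(benzyloxy)-2-[3-(benzyloxy)-5-methylphenoxy]-5-methoxyphenyl}methyl hexadecanoate | CCCCCCCCCCCCCCCC(=O)OCc1cc(OC)cc(OCc2ccccc2)c1Oc1cc(C)cc(OCc2ccccc2)c1
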